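**Retrosynthetic overview**

- Feature: ring A of the flavonol is a resorcinol in which C6, carrying the (R)-α-cyclogeranylmethyl group, lies between the oxygenated carbons C5 and C7 while C8 is C–H. Rings C and B together are a 2-aryl-3-hydroxypyran-4-one, which is an arylated kojic acid core.
- Ring A is disconnected at C4a–C5, C5–C6, C7–C8 and C8–C8a into a pyran-4-one diazomethyl ketone and a siloxyalkyne R–C≡C–OSi(i-Pr)3 (photo-Wolff/ketene benzannulation of the Danheiser type).
- The diazo ketone comes from kojic acid (ring C): iodination at C6, MOM ether, Suzuki arylation (ring B), then CH2OH → CO2H → COCHN2.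
- The siloxyalkyne comes from the (R)-α-cyclogeranylacetic ester by ynolate homologation. The ester comes from (S)-2,4,4-trimethylcyclohex-2-enol by Johnson–Claisen chirality transfer, and the alcohol from CBS reduction of the Robinson enone of isobutyraldehyde and ethyl vinyl ketone.
- Ring order: the cyclohexene ring is made, ring C is bought, ring B is attached, and ring A is closed last; two deprotections follow.

Key step: step 10

Remark: ring A positions (C4a, C5–C8, C8a) follow flavone numbering, and in the oxazaborolidine reduction the α-methylated alkenyl arm of 2,4,4-trimethylcyclohex-2-enone is assumed to act as the larger carbonyl substituent.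

**Route**

Step 1
Reactants: 1 kojic acid
Product: 2 5-hydroxy-2-(hydroxymethyl)-6-iodo-4H-pyran-4-one
Conditions: I2 (1.05 equiv), Na2CO3, H2O, 0 °C to rt; then aq. HCl to pH 2
Reagents that add atoms: iodine, II
Why: The enolic C5 hydroxyl of kojic acid activates its only free ortho carbon (C6), so iodine should substitute the enolate there by electrophilic substitution of the phenol-ortho-iodination type.

Step 2
Reactants: 2 5-hydroxy-2-(hydroxymethyl)-6-iodo-4H-pyran-4-one
Product: 3 2-(hydroxymethyl)-6-iodo-5-(methoxymethoxy)-4H-pyran-4-one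
Conditions: MOMCl (1.1 equiv), i-Pr2NEt, CH2Cl2, 0 °C
Reagents that add atoms: chloromethyl methyl ether, COCCl
Why: The enolic hydroxyl is far more acidic than the primary alcohol and is the one ionised by the amine base, so one equivalent of chloromethyl methyl ether at 0 °C should alkylate it selectively (O-alkylation of an enolate by an α-chloro ether).

Step 3
Reactants: 3 2-(hydroxymethyl)-6-iodo-5-(methoxymethoxy)-4H-pyran-4-one; 4 4-(methoxymethoxy)phenylboronic acid
Product: 5 6-(hydroxymethyl)-3-(methoxymethoxy)-2-[4-(methoxymethoxy)phenyl]-4H-pyran-4-one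
Conditions: Pd(PPh3)4 (5 mol %), Na2CO3, DME/H2O, 80 °C
Reagents that add atoms: none
Why: Suzuki–Miyaura coupling, in which the C–I bond at the β-carbon of the pyranone enone adds readily to zerovalent palladium and the acetals and the free alcohol tolerate aqueous carbonate.

Step 4
Reactants: 5 6-(hydroxymethyl)-3-(methoxymethoxy)-2-[4-(methoxymethoxy)phenyl]-4H-pyran-4-one
Product: 7 5-(methoxymethoxy)-6-[4-(methoxymethoxy)phenyl]-4-oxo-4H-pyran-2-carboxylic acid, via pyran-2-carbaldehyde 6 (not isolated)
Conditions: TEMPO (20 mol %), PhI(OAc)2 (2.2 equiv), MeCN/H2O (1:1), rt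
Reagents that add atoms: water, O
Why: Oxoammonium (TEMPO/PhI(OAc)2) oxidation takes the allylic-type primary alcohol to aldehyde 6, whose hydrate is oxidised on to the acid in the aqueous medium, under conditions mild enough for both MOM acetals.

Step 5
Reactants: 7 5-(methoxymethoxy)-6-[4-(methoxymethoxy)phenyl]-4-oxo-4H-pyran-2-carboxylic acid
Product: 9 6-(2-diazoacetyl)-3-(methoxymethoxy)-2-[4-(methoxymethoxy)phenyl]-4H-pyran-4-one, via isobutyl carbonic mixed anhydride 8 (not isolated)
Conditions: i-BuOCOCl, N-methylmorpholine, THF, −15 °C; then CH2N2 (2.5 equiv), Et2O, −15 to 0 °C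
Reagents that add atoms: diazomethane, C=[N+]=[N-] (isobutyl chloroformate, CC(C)COC(Cl)=O, leaves atoms only in intermediate 8)
Why: Acylation of diazomethane by the mixed carbonic anhydride (the first stage of an Arndt–Eistert sequence) gives the diazomethyl ketone without any strong acid, so the MOM acetals survive, and low temperature plus a small excess of diazomethane limits dipolar addition to the pyranone double bond.

Step 6
Reactants: 10 isobutyraldehyde; 11 ethyl vinyl ketone
Product: 13 2,4,4-trimethylcyclohex-2-en-1-one, via 2,2-dimethyl-5-oxoheptanal 12 (not isolated)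
Conditions: H2SO4 (cat.), neat, 45–50 °C; then toluene, reflux, Dean–Stark
Reagents that add atoms: none
Why: Acid-catalysed Robinson annulation, that is Michael addition of the aldehyde enol to the vinyl ketone and intramolecular aldol condensation of keto aldehyde 12, in which only the ethyl-side α-carbon of the ketone can close a six-membered ring onto the non-enolisable aldehyde.

Step 7
Reactants: 13 2,4,4-trimethylcyclohex-2-en-1-one
Product: 14 (1S)-2,4,4-trimethylcyclohex-2-en-1-ol
Conditions: (R)-2-methyl-CBS-oxazaborolidine (10 mol %), BH3·SMe2, THF, −20 °C, slow addition of 13; MeOH quench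
Reagents that add atoms: none
Why: Corey–Bakshi–Shibata reduction, in which borane bound to the oxazaborolidine nitrogen delivers hydride to the ketone face fixed by placing the α-methylalkenyl arm as the large substituent, so the (R)-catalyst should set the (S)-carbinol centre by 1,2-reduction.

Step 8
Reactants: 14 (1S)-2,4,4-trimethylcyclohex-2-en-1-ol
Product: 16 ethyl 2-[(1R)-2,6,6-trimethylcyclohex-2-en-1-yl]acetate, via mixed ketene acetal 15 (not isolated)
Conditions: MeC(OEt)3 (excess), EtCO2H (cat.), 140 °C, distillation of EtOH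
Reagents that add atoms: triethyl orthoacetate, CCOC(C)(OCC)OCC
Why: Johnson–Claisen rearrangement, in which the [3,3] shift of ketene acetal 15 is suprafacial across the ring, so the new C–C bond forms at the old alkene CH next to the gem-dimethyl carbon on the face that carried the oxygen, which turns the (S)-carbinol centre into the (1R)-centre of the α-cyclogeranyl unit and moves the double bond into its final position.

Step 9
Reactants: 16 ethyl 2-[(1R)-2,6,6-trimethylcyclohex-2-en-1-yl]acetate
Product: 19 triisopropyl{3-[(1R)-2,6,6-trimethylcyclohex-2-en-1-yl]prop-1-ynyloxy}silane, via lithium dibromoenolate 17 (not isolated), via lithium ynolate 18 (not isolated)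
Conditions: CH2Br2, lithium 2,2,6,6-tetramethylpiperidide (LiTMP, 2.2 equiv), THF, −78 °C; n-BuLi (excess), −78 °C to rt; then i-Pr3SiCl, −78 °C to rt
Reagents that add atoms: dibromomethane, BrCBr; chlorotriisopropylsilane, CC(C)[Si](Cl)(C(C)C)C(C)C (the lithium of 17 and 18 comes from LiTMP and n-BuLi)
Why: Kowalski ynolate synthesis, in which dibromomethyllithium adds to the ester, bromine–lithium exchange of dibromoenolate 17 triggers 1,2-shift of the alkyl group with loss of bromide to give ynolate 18, and the bulky silyl chloride should react at oxygen, while the stereocentre is β to the reacting carbonyl and is not touched.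

Step 10
Reactants: 9 6-(2-diazoacetyl)-3-(methoxymethoxy)-2-[4-(methoxymethoxy)phenyl]-4H-pyran-4-one; 19 triisopropyl{3-[(1R)-2,6,6-trimethylcyclohex-2-en-1-yl]prop-1-ynyloxy}silane
Product: 23 5-hydroxy-3-(methoxymethoxy)-2-[4-(methoxymethoxy)phenyl]-7-(triisopropylsilyloxy)-6-{[(1R)-2,6,6-trimethylcyclohex-2-en-1-yl]methyl}chromen-4-one, via pyranylketene 20 (not isolated), via 4-pyranylcyclobutenone 21 (not isolated), via dienylketene 22 (not isolated)
Conditions: 19 (1.5 equiv), ClCH2CH2Cl (degassed, 0.1 M), 450 nm LEDs, 20 °C until 9 is consumed; then 80 °C in the dark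
Reagents that add atoms: none
Why: Blue light should excite only the n→π* band of the diazo ketone in 9, and loss of N2 with 1,2-shift of pyranone C6 (flavone C8a) to the former diazo carbon (C8) gives pyranylketene 20 (photochemical Wolff rearrangement); the alkyl-bearing, nucleophilic alkyne carbon of 19 then attacks the ketene carbonyl carbon in a [2+2] cycloaddition (C5–C6 and C7–C8 bonds) to give cyclobutenone 21, which opens on warming by 4π-electrocyclic cleavage to dienylketene 22. Ring A then closes by a 6π-electrocyclisation in which the electrophilic ketene carbon (C5) bonds to the enol-ether β-carbon C5–H of the pyranone (flavone C4a), and tautomerisation of the cyclohexadienone gives the chelated C5 phenol. The closest known reaction is the Danheiser benzannulation of α,β-unsaturated, aryl and heteroaryl diazomethyl ketones with siloxyalkynes; here the 2π partner is the C5=C6 bond of a pyran-4-one, a member of that class not yet tried, which has little aromatic stabilisation to lose and is polarised in the matched sense. No stereocentre is formed (the sp3 carbon of 21 is lost on ring opening) and the remote (R)-centre of 19 is untouched under neutral conditions. The step needs regioselectivity in the [2+2] step, secured by the oxygen substituent of the siloxyalkyne, which makes the alkyl-bearing carbon the nucleophile and so places the side chain at C6 between the two oxygens and not at C8; it needs selective excitation, secured by the 450 nm source at which the aryl pyranone chromophore should not absorb; and the product phenol is shielded from acylation by ketene 20 through its hydrogen bond to the C4 carbonyl and its flanking side chain.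

Step 11
Reactants: 23 5-hydroxy-3-(methoxymethoxy)-2-[4-(methoxymethoxy)phenyl]-7-(triisopropylsilyloxy)-6-{[(1R)-2,6,6-trimethylcyclohex-2-en-1-yl]methyl}chromen-4-one
Product: 24 3,5-dihydroxy-2-(4-hydroxyphenyl)-7-(triisopropylsilyloxy)-6-{[(1R)-2,6,6-trimethylcyclohex-2-en-1-yl]methyl}chromen-4-one
Conditions: aq. HCl (2 M), MeOH/THF, 40 °C
Reagents that add atoms: none
Why: Acid-catalysed acetal exchange with methanol removes both MOM groups, and it is run while the C7 oxygen is still silylated and the C5 hydroxyl is tied to the C4 carbonyl by a hydrogen bond, so that no free nucleophilic phenol flanks the acid-sensitive trisubstituted alkene (any early loss of the silyl group only gives the target itself).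

Step 12
Reactants: 24 3,5-dihydroxy-2-(4-hydroxyphenyl)-7-(triisopropylsilyloxy)-6-{[(1R)-2,6,6-trimethylcyclohex-2-en-1-yl]methyl}chromen-4-one
Product: 25 Ugonin G
Conditions: Bu4NF, AcOH (1:1), THF, 0 °C, under argon
Reagents that add atoms: none
Why: Fluoride cleaves the aryl Si–O bond (desilylation driven by the strong Si–F bond), and the acetic acid buffer keeps the polyphenol out of strongly basic solution.

**Compound list**

1 | kojic acid, 5-hydroxy-2-(hydroxymethyl)-4H-pyran-4-one | OCc1cc(=O)c(O)co1 | starting material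
2 | 5-hydroxy-2-(hydroxymethyl)-6-iodo-4H-pyran-4-one | OCc1cc(=O)c(O)c(I)o1 | intermediate
3 | 2-(hydroxymethyl)-6-iodo-5-(methoxymethoxy)-4H-pyran-4-one | OCc1cc(=O)c(OCOC)c(I)o1 | intermediate
4 | 4-(methoxymethoxy)phenylboronic acid | COCOc1ccc(B(O)O)cc1 | starting material
5 | 6-(hydroxymethyl)-3-(methoxymethoxy)-2-[4-(methoxymethoxy)phenyl]-4H-pyran-4-one | OCc1cc(=O)c(OCOC)c(-c2ccc(OCOC)cc2)o1 | intermediate
6 | 5-(methoxymethoxy)-6-[4-(methoxymethoxy)phenyl]-4-oxo-4H-pyran-2-carbaldehyde | O=Cc1cc(=O)c(OCOC)c(-c2ccc(OCOC)cc2)o1 | intermediate (not isolated)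
7 | 5-(methoxymethoxy)-6-[4-(methoxymethoxy)phenyl]-4-oxo-4H-pyran-2-carboxylic acid | OC(=O)c1cc(=O)c(OCOC)c(-c2ccc(OCOC)cc2)o1 | intermediate
8 | isobutyl carbonic mixed anhydride of acid 7 | CC(C)COC(=O)OC(=O)c1cc(=O)c(OCOC)c(-c2ccc(OCOC)cc2)o1 | intermediate (not isolated)
9 | 6-(2-diazoacetyl)-3-(methoxymethoxy)-2-[4-(methoxymethoxy)phenyl]-4H-pyran-4-one | [N-]=[N+]=CC(=O)c1cc(=O)c(OCOC)c(-c2ccc(OCOC)cc2)o1 | intermediate (key-step precursor)
10 | isobutyraldehyde | CC(C)C=O | starting material
11 | ethyl vinyl ketone (pent-1-en-3-one) | CCC(=O)C=C | starting material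
12 | 2,2-dimethyl-5-oxoheptanal | CCC(=O)CCC(C)(C)C=O | intermediate (not isolated)
13 | 2,4,4-trimethylcyclohex-2-en-1-one | CC1=CC(C)(C)CCC1=O | intermediate
14 | (1S)-2,4,4-trimethylcyclohex-2-en-1-ol | CC1=CC(C)(C)CC[C@@H]1O | intermediate
15 | 1-ethoxy-1-{[(1S)-2,4,4-trimethylcyclohex-2-en-1-yl]oxy}ethene | C=C(OCC)O[C@@H]1C(C)=CC(C)(C)CC1 | intermediate (not isolated)
16 | ethyl 2-[(1R)-2,6,6-trimethylcyclohex-2-en-1-yl]acetate | CC1=CCCC(C)(C)[C@H]1CC(=O)OCC | intermediate
17 | lithium 1,1-dibromo-3-[(1R)-2,6,6-trimethylcyclohex-2-en-1-yl]prop-1-en-2-olate | CC1=CCCC(C)(C)[C@H]1CC(O[Li])=C(Br)Br | intermediate (not isolated)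
18 | lithium 3-[(1R)-2,6,6-trimethylcyclohex-2-en-1-yl]prop-1-yn-1-olate | CC1=CCCC(C)(C)[C@H]1CC#CO[Li] | intermediate (not isolated)
19 | triisopropyl{3-[(1R)-2,6,6-trimethylcyclohex-2-en-1-yl]prop-1-ynyloxy}silane | CC1=CCCC(C)(C)[C@H]1CC#CO[Si](C(C)C)(C(C)C)C(C)C | intermediate (key-step precursor)
20 | 3-(methoxymethoxy)-2-[4-(methoxymethoxy)phenyl]-6-(2-oxoethenyl)-4H-pyran-4-one | O=C=Cc1cc(=O)c(OCOC)c(-c2ccc(OCOC)cc2)o1 | intermediate (not isolated)
21 | 4-{5-(methoxymethoxy)-6-[4-(methoxymethoxy)phenyl]-4-oxo-4H-pyran-2-yl}-3-(triisopropylsilyloxy)-2-{[(1R)-2,6,6-trimethylcyclohex-2-en-1-yl]methyl}cyclobut-2-en-1-one, both C4 epimers | CC1=CCCC(C)(C)[C@H]1CC1=C(O[Si](C(C)C)(C(C)C)C(C)C)C(c2cc(=O)c(OCOC)c(-c3ccc(OCOC)cc3)o2)C1=O | intermediate (not isolated)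
22 | dienylketene, 4-{5-(methoxymethoxy)-6-[4-(methoxymethoxy)phenyl]-4-oxo-4H-pyran-2-yl}-3-(triisopropylsilyloxy)-2-{[(1R)-2,6,6-trimethylcyclohex-2-en-1-yl]methyl}buta-1,3-dien-1-one, pyranyl group cis to the ketene-bearing carbon | CC1=CCCC(C)(C)[C@H]1CC(=C=O)/C(O[Si](C(C)C)(C(C)C)C(C)C)=C\c1cc(=O)c(OCOC)c(-c2ccc(OCOC)cc2)o1 | intermediate (not isolated)
23 | 5-hydroxy-3-(methoxymethoxy)-2-[4-(methoxymethoxy)phenyl]-7-(triisopropylsilyloxy)-6-{[(1R)-2,6,6-trimethylcyclohex-2-en-1-yl]methyl}chromen-4-one | CC1=CCCC(C)(C)[C@H]1Cc1c(O[Si](C(C)C)(C(C)C)C(C)C)cc2oc(-c3ccc(OCOC)cc3)c(OCOC)c(=O)c2c1O | intermediate (key-step product)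
24 | 3,5-dihydroxy-2-(4-hydroxyphenyl)-7-(triisopropylsilyloxy)-6-{[(1R)-2,6,6-trimethylcyclohex-2-en-1-yl]methyl}chromen-4-one | CC1=CCCC(C)(C)[C@H]1Cc1c(O[Si](C(C)C)(C(C)C)C(C)C)cc2oc(-c3ccc(O)cc3)c(O)c(=O)c2c1O | intermediate
25 | Ugonin G, 3,5,7-trihydroxy-2-(4-hydroxyphenyl)-6-{[(1R)-2,6,6-trimethylcyclohex-2-en-1-yl]methyl}chromen-4-one | CC1=CCCC(C)(C)[C@H]1Cc1c(O)cc2oc(-c3ccc(O)cc3)c(O)c(=O)c2c1O | target

**Step count**

Total: 12 steps. Longest linear sequence: 8 steps (steps 1–5, then 10–12, from kojic acid). The side-chain branch is 4 steps (6–9) before the convergent step 10.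

**Steps most likely to fail**

1. Step 10 (benzannulation). The pyranone chromophore may be destroyed by light, the carbene may react before the 1,2-shift, or ketene 20 may be consumed by dimerisation. The fallback forms the same ketene thermally in the dark, as in the known resorcinol annulation of siloxyalkynes with vinylketenes made by dehydrohalogenation. It sets out from 9: Wolff rearrangement with silver benzoate (PhCO2Ag) and Et3N in aqueous THF should give 2-{5-(methoxymethoxy)-6-[4-(methoxymethoxy)phenyl]-4-oxo-4H-pyran-2-yl}acetic acid F1. 1-Chloro-N,N,2-trimethylpropenylamine in CH2Cl2 at 0 °C should convert it under neutral conditions into the acetyl chloride F2. Slow addition of Et3N to F2 and alkyne 19 in toluene at 80 °C should generate ketene 20, which proceeds through 21 and 22 and comes back to the route at 23.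

2. Step 5 (diazo ketone). Diazomethane may add as a 1,3-dipole to the electron-poor pyranone double bond, or attack the carbonate carbonyl of 8 and return the acid as an ester. The fallback avoids diazomethane by detrifluoroacetylative diazo transfer. It sets out from 5: MnO2 in CH2Cl2 should give aldehyde 6, now isolated. MeMgBr in THF at −78 °C should add to the aldehyde in preference to the vinylogous ester carbonyl to give racemic 6-(1-hydroxyethyl)-3-(methoxymethoxy)-2-[4-(methoxymethoxy)phenyl]-4H-pyran-4-one F3. Dess–Martin periodinane should oxidise it to the 6-acetyl pyranone F4. LiN(SiMe3)2 and CF3CO2CH2CF3 in THF at −78 °C should give the trifluoromethyl 1,3-diketone F5. Methanesulfonyl azide with Et3N and water in MeCN should then transfer the diazo group with loss of the trifluoroacetyl group, coming back to the route at 9.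

3. Step 9 (siloxyalkyne). The ester may be enolised instead of adding dibromomethyllithium, or the carbenoid rearrangement of 17 may be incomplete, which leaves bromo ketones in place of ynolate 18. The fallback reaches the same ynolate by oxidation of a lithium acetylide. It sets out from 16: i-Bu2AlH in CH2Cl2 at −78 °C should give 2-[(1R)-2,6,6-trimethylcyclohex-2-en-1-yl]acetaldehyde F6. Dimethyl (1-diazo-2-oxopropyl)phosphonate with K2CO3 in MeOH (Ohira–Bestmann) should give 3-[(1R)-2,6,6-trimethylcyclohex-2-en-1-yl]prop-1-yne F7. Deprotonation with n-BuLi and oxidation of the acetylide with lithium tert-butyl peroxide (from t-BuOOH and LiN(SiMe3)2) in THF should give ynolate 18, and i-Pr3SiOTf should silylate it on oxygen, coming back to the route at 19.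

**Further compounds**

F1 | step 10 | 2-{5-(methoxymethoxy)-6-[4-(methoxymethoxy)phenyl]-4-oxo-4H-pyran-2-yl}acetic acid | OC(=O)Cc1cc(=O)c(OCOC)c(-c2ccc(OCOC)cc2)o1
F2 | step 10 | 2-{5-(methoxymethoxy)-6-[4-(methoxymethoxy)phenyl]-4-oxo-4H-pyran-2-yl}acetyl chloride | ClC(=O)Cc1cc(=O)c(OCOC)c(-c2ccc(OCOC)cc2)o1
F3 | step 5 | 6-(1-hydroxyethyl)-3-(methoxymethoxy)-2-[4-(methoxymethoxy)phenyl]-4H-pyran-4-one, racemic | CC(O)c1cc(=O)c(OCOC)c(-c2ccc(OCOC)cc2)o1
F4 | step 5 | 6-acetyl-3-(methoxymethoxy)-2-[4-(methoxymethoxy)phenyl]-4H-pyran-4-one | CC(=O)c1cc(=O)c(OCOC)c(-c2ccc(OCOC)cc2)o1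
F5 | step 5 | 4,4,4-trifluoro-1-{5-(methoxymethoxy)-6-[4-(methoxymethoxy)phenyl]-4-oxo-4H-pyran-2-yl}butane-1,3-dione | O=C(CC(=O)C(F)(F)F)c1cc(=O)c(OCOC)c(-c2ccc(OCOC)cc2)o1
F6 | step 9 | 2-[(1R)-2,6,6-trimethylcyclohex-2-en-1-yl]acetaldehyde | CC1=CCCC(C)(C)[C@H]1CC=O
F7 | step 9 | 3-[(1R)-2,6,6-trimethylcyclohex-2-en-1-yl]prop-1-yne | CC1=CCCC(C)(C)[C@H]1CC#C
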